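**Retrosynthetic overview**
1. Salimabromide ⇒ late twofold aromatic bromination ortho to the ethyl group; ring C (γ-lactone) is closed just before that by acidolysis of a PMB ether/tert-butyl ester pair on the tricyclic enone 19.
2. Key disconnection of 19: rings B and D together, by cutting the bond between the benzylic CH and the CH α to the ester (Michael addition) and the enone CH=CH bond (aldol condensation). This is a formal intramolecular (4+3) annulation triggered by fluoride opening of a 2-siloxycyclopropanecarboxylate (15).
3. Enabling feature: in ring D the methyl-bearing quaternary carbon links the enone β-CH (an aldehyde carbon before condensation) and the CH α to the lactone carbonyl, i.e. a γ-oxo ester, which is the open form of a donor–acceptor cyclopropane. The other four ring D carbons (benzylic CH, O–CH, C=O, enone α-CH) are an α-alkoxy enone whose oxygen blocks the competing aldol and later becomes the lactone oxygen.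
4. The cyclopropane (temporary ring) comes from enantioselective copper-catalysed cyclopropanation of a silyl enol ether, which sets the quaternary stereocentre next to the gem-dimethyl carbon; the aryl–C(CH3)2 bond comes from SNAr on 2-bromo-4-ethyl-1-fluorobenzene.
5. Ring order: A (purchased) → cyclopropane (step 7) → B + D (step 11) → C (step 12).

Key step: step 11

Locants used in the text: C-q (methyl-bearing quaternary carbon), C-g (gem-dimethyl carbon), C-b (benzylic CH), C-e (CH α to the ester/lactone carbonyl), C-o (O-bearing CH α to the ketone), C-α=C-β (enone CH=CH, C-β on C-q); ring A arene, ring B six-membered carbocycle, ring C lactone, ring D cycloheptenone.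

Assumption (chemistry): the (S,S)-ligand in step 7 is taken to deliver the carbene to the enol ether face that gives the (R)-quaternary carbon drawn (the (R,R)-ligand is used if the opposite sense is found), and centres that become sp2 again in step 11 (enone geometry of 15, ester-bearing ring carbon of 9) are drawn as the expected major isomers.

**Step 1**
Reactants: 1 1-(3-bromo-4-fluorophenyl)ethan-1-one
Product: 2 2-bromo-4-ethyl-1-fluorobenzene
Conditions: Et3SiH (3 equiv), TFA, 60 °C
Reagents that add atoms: none
Why: Ionic hydrogenation of an aryl ketone (hydride transfer from the silane to the protonated ketone and then to the benzylic cation) should take the acetyl group down to ethyl and leave the C–F and C–Br bonds untouched; no stereocentre is formed.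

**Step 2**
Reactants: 2 2-bromo-4-ethyl-1-fluorobenzene
Product: 3 2-(2-bromo-4-ethylphenyl)-2-methylpropanenitrile
Conditions: isobutyronitrile (3 equiv), KN(SiMe3)2 (1.5 equiv), toluene, 65 °C
Reagents that add atoms: isobutyronitrile, CC(C)C#N
Why: Nucleophilic aromatic substitution (addition–elimination) of the aryl fluoride by the potassium anion of the tertiary nitrile builds the aryl–C(CH3)2 bond; fluoride is the better nucleofuge and the ortho bromine activates the position inductively, so the bromide is kept as the later ortho handle.

**Step 3**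
Reactants: 3 2-(2-bromo-4-ethylphenyl)-2-methylpropanenitrile
Product: 5 3-(2-bromo-4-ethylphenyl)-3-methylbutan-2-one, via magnesium ketimide 4 (not isolated)
Conditions: MeMgBr (2.5 equiv), toluene/Et2O, 90 °C; then 2 M HCl, THF, 23 °C
Reagents that add atoms: methylmagnesium bromide, C[Mg]Br; water, O
Why: Grignard addition to a nitrile stops at the magnesium ketimide, which cannot take up a second equivalent, and acidic hydrolysis then gives the methyl ketone; no stereocentre is formed.

**Step 4**
Reactants: 5 3-(2-bromo-4-ethylphenyl)-3-methylbutan-2-one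
Product: 6 2-bromo-4-ethyl-1-(4-methoxy-2,3-dimethylbut-3-en-2-yl)benzene (E/Z mixture)
Conditions: Ph3P(CH2OMe)Cl (2.5 equiv), KOt-Bu (2.4 equiv), THF, 0 → 60 °C
Reagents that add atoms: (methoxymethyl)triphenylphosphonium chloride, COC[P+](c1ccccc1)(c1ccccc1)c1ccccc1.[Cl-]
Why: Wittig methoxymethylenation of the hindered methyl ketone gives the one-carbon-homologated enol ether; its geometry is irrelevant because the next step destroys it.

**Step 5**
Reactants: 6 2-bromo-4-ethyl-1-(4-methoxy-2,3-dimethylbut-3-en-2-yl)benzene
Product: 7 3-(2-bromo-4-ethylphenyl)-2,3-dimethylbutanal (racemic)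
Conditions: 2 M HCl, THF, 23 °C
Reagents that add atoms: water, O
Why: Acid-catalysed enol ether hydrolysis (protonation at carbon, addition of water, loss of methanol) gives the α-branched aldehyde; its α-stereocentre is racemic and is removed again in step 6.

**Step 6**
Reactants: 7 3-(2-bromo-4-ethylphenyl)-2,3-dimethylbutanal
Product: 8 (E)-{[3-(2-bromo-4-ethylphenyl)-2,3-dimethylbut-1-en-1-yl]oxy}(tert-butyl)dimethylsilane
Conditions: TBSOTf (1.3 equiv), Et3N (2 equiv), CH2Cl2, 0 → 23 °C
Reagents that add atoms: tert-butyldimethylsilyl trifluoromethanesulfonate, CC(C)(C)[Si](C)(C)OS(=O)(=O)C(F)(F)F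
Why: Soft enolisation with O-silylation of the aldehyde gives the trisubstituted silyl enol ether, in which the silyloxy group should sit trans to the bulky aryl-isopropyl group (E) for steric reasons.

**Step 7**
Reactants: 8 (E)-silyl enol ether
Product: 9 tert-butyl (1S,2R,3S)-2-[2-(2-bromo-4-ethylphenyl)propan-2-yl]-3-[(tert-butyldimethylsilyl)oxy]-2-methylcyclopropane-1-carboxylate
Conditions: tert-butyl diazoacetate (1.5 equiv, slow addition), [Cu(MeCN)4]PF6 (2 mol%), (S,S)-t-Bu-box (2.4 mol%), CH2Cl2, 23 °C
Reagents that add atoms: tert-butyl diazoacetate, CC(C)(C)OC(=O)C=[N+]=[N-]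
Why: Copper-carbene cyclopropanation of an electron-rich silyl enol ether with a diazoacetate under a chiral bis(oxazoline)–copper catalyst is stereospecific with respect to the alkene; the ligand selects the alkene face and thereby sets the methyl-bearing quaternary carbon C-q (R), and the bulky ester should end up trans to the aryl-isopropyl group (this last centre is lost again in step 11).

**Step 8**
Reactants: 9 bromoaryl siloxycyclopropane ester
Product: 11 tert-butyl (1S,2R,3S)-3-[(tert-butyldimethylsilyl)oxy]-2-[2-(4-ethyl-2-formylphenyl)propan-2-yl]-2-methylcyclopropane-1-carboxylate, via aryllithium 10 (not isolated)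
Conditions: n-BuLi (1.1 equiv), THF, −95 °C; DMF (3 equiv), −95 → −40 °C; H2O
Reagents that add atoms: N,N-dimethylformamide, CN(C)C=O
Why: Bromine–lithium exchange followed by formylation with DMF converts the aryl bromide into the benzaldehyde; at −95 °C the hindered tert-butyl ester should be spared, and because it is trans to the aryl-bearing substituent on the three-membered ring a Parham-type ring closure is geometrically excluded.

**Step 9**
Reactants: 12 dimethyl (1-diazo-2-oxopropyl)phosphonate; 13 (4-methoxyphenyl)methanol
Product: 14 dimethyl {1-[(4-methoxyphenyl)methoxy]-2-oxopropyl}phosphonate (racemic)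
Conditions: Rh2(OAc)4 (1 mol%), 13 (1.5 equiv), toluene, 80 °C
Reagents that add atoms: none
Why: Rhodium-carbene O–H insertion of an α-diazo-β-ketophosphonate into a primary alcohol gives the α-alkoxy-β-ketophosphonate; the new centre is racemic and becomes sp2 in step 10.

**Step 10**
Reactants: 11 formylaryl siloxycyclopropane ester; 14 α-(PMB-oxy)-β-ketophosphonate
Product: 15 tert-butyl (1S,2R,3S)-3-[(tert-butyldimethylsilyl)oxy]-2-[2-(4-ethyl-2-{(1Z)-2-[(4-methoxyphenyl)methoxy]-3-oxobut-1-en-1-yl}phenyl)propan-2-yl]-2-methylcyclopropane-1-carboxylate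
Conditions: 14 (1.3 equiv), NaH (1.2 equiv), THF, 0 → 50 °C
Reagents that add atoms: none
Why: Horner–Wadsworth–Emmons olefination of the non-enolisable benzaldehyde with the α-alkoxy-β-ketophosphonate anion gives the α-(PMB-oxy) enone, expected mainly as the (Z)-isomer (aryl trans to acetyl); the geometry is not carried into later stereocentres.

**Step 11**
Reactants: 15 siloxycyclopropane α-alkoxy enone
Product: 19 tricyclic enone tert-butyl ester (rings A B D; C-b S; C-e R; C-q R; C-o S; PMB ether on C-o), via ester enolate aldehyde 16 (not isolated), via Michael adduct enolate 17 (not isolated), via aldolate 18 (not isolated)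
Conditions: CsF (3 equiv), DMF, 0 → 23 °C, then 60 °C
Reagents that add atoms: none
Why: Proposed new method: fluoride removes the silyl group, the cyclopropanolate opens by strain-driven retro-aldol cleavage of the bond between the oxygen-bearing and the ester-bearing ring carbons to give the neopentyl aldehyde and the tert-butyl ester enolate 16, which adds in a 6-exo-trig Michael addition to the benzylic carbon of the α-alkoxy enone (ring B, bond C-b–C-e) to give enolate 17; proton transfer to the methyl-side enolate, 7-(enolexo)-exo-trig aldol addition to the aldehyde (ring D, aldolate 18) and E1cB dehydration then give the enone (bond C-α=C-β), overall a formal intramolecular (4+3) annulation of a donor–acceptor cyclopropane with an enone. The closest known reaction types are the fluoride-induced ring opening of 2-siloxycyclopropanecarboxylates to γ-oxo ester enolates with in situ Michael trapping, and the Robinson-type Michael/aldol condensation sequence. C-q is already in place; at C-b the enone arm should take the pseudo-axial position of the forming half-chair to avoid the peri hydrogen and then lies syn to the small planar formyl group on C-q and not to its methyl group, which is the only arrangement that can bridge to ring D (a trans adduct cannot cyclise); at C-e the ester takes the equatorial position away from the syn-axial methyl of C-g; C-o stays epimerisable and should place the PMB-oxy group away from the arene. The step needs the ester enolate to form in the presence of the more acidic methyl ketone, which the silyl trigger secures without external base, and it needs the aldol to run at the methyl carbon and not at C-o, which the PMB-oxy substituent secures because an aldol at C-o would give a quaternary, non-dehydratable and therefore reversible adduct. The tert-butyl ester suppresses Claisen condensation of the methyl ketone enolate with the ester.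

**Step 12**
Reactants: 19 tricyclic enone tert-butyl ester
Product: 21 didebromo-salimabromide (tetracyclic lactone; C-b S; C-o S; C-e R; C-q R), via hydroxy acid 20 (not isolated)
Conditions: TFA/CH2Cl2 (1:3), anisole (5 equiv), 0 → 23 °C; then TsOH·H2O (10 mol%), toluene, 60 °C
Reagents that add atoms: none
Why: Acidolysis cleaves the PMB ether (benzylic cation trapped by anisole) and the tert-butyl ester (loss of isobutene), and the resulting γ-hydroxy acid closes the γ-lactone (ring C) by acid-catalysed lactonisation, which is only possible with oxygen and carboxyl on the same face, so the configuration at C-o is fixed by the ring, any C-o epimer converging through the enol of the ketone.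

**Step 13**
Reactants: 21 didebromo-salimabromide
Product: 23 salimabromide, via monobromide 22 (not isolated)
Conditions: NBS (2.3 equiv), TFA, H2SO4 (0.5 equiv), 0 → 23 °C, dark
Reagents that add atoms: N-bromosuccinimide, O=C1CCC(=O)N1Br
Why: Electrophilic aromatic bromination (NBS activated by strong acid) should take place at the two positions ortho to the ethyl group, first the one para and then the one ortho to the C-b-bearing carbon, each activated by two alkyl groups, whereas the third free position is flanked by C-g; the protonated enone is deactivated towards bromine addition and the only α-hydrogen of the ketone sits on the bridgehead lactone carbon C-o, whose enolisation is disfavoured.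

**Compound list**
1 | 1-(3-bromo-4-fluorophenyl)ethan-1-one | CC(=O)c1ccc(F)c(Br)c1 | starting material
2 | 2-bromo-4-ethyl-1-fluorobenzene | CCc1ccc(F)c(Br)c1 | intermediate
3 | 2-(2-bromo-4-ethylphenyl)-2-methylpropanenitrile | CCc1ccc(c(Br)c1)C(C)(C)C#N | intermediate
4 | N-bromomagnesio ketimide of 3-(2-bromo-4-ethylphenyl)-3-methylbutan-2-one (not isolated) | CCc1ccc(c(Br)c1)C(C)(C)C(C)=N[Mg]Br | intermediate
5 | 3-(2-bromo-4-ethylphenyl)-3-methylbutan-2-one | CCc1ccc(c(Br)c1)C(C)(C)C(C)=O | intermediate
6 | 2-bromo-4-ethyl-1-(4-methoxy-2,3-dimethylbut-3-en-2-yl)benzene (E/Z mixture) | CCc1ccc(c(Br)c1)C(C)(C)C(C)=COC | intermediate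
7 | 3-(2-bromo-4-ethylphenyl)-2,3-dimethylbutanal (racemic) | CCc1ccc(c(Br)c1)C(C)(C)C(C)C=O | intermediate
8 | (E)-{[3-(2-bromo-4-ethylphenyl)-2,3-dimethylbut-1-en-1-yl]oxy}(tert-butyl)dimethylsilane | CCc1ccc(c(Br)c1)C(C)(C)/C(C)=C/O[Si](C)(C)C(C)(C)C | intermediate
9 | tert-butyl (1S,2R,3S)-2-[2-(2-bromo-4-ethylphenyl)propan-2-yl]-3-[(tert-butyldimethylsilyl)oxy]-2-methylcyclopropane-1-carboxylate | CCc1ccc(c(Br)c1)C(C)(C)[C@]2(C)[C@@H](O[Si](C)(C)C(C)(C)C)[C@H]2C(=O)OC(C)(C)C | intermediate
10 | aryllithium derived from 9 (Li in place of Br; not isolated) | CCc1ccc(c([Li])c1)C(C)(C)[C@]2(C)[C@@H](O[Si](C)(C)C(C)(C)C)[C@H]2C(=O)OC(C)(C)C | intermediate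
11 | tert-butyl (1S,2R,3S)-3-[(tert-butyldimethylsilyl)oxy]-2-[2-(4-ethyl-2-formylphenyl)propan-2-yl]-2-methylcyclopropane-1-carboxylate | CCc1ccc(c(C=O)c1)C(C)(C)[C@]2(C)[C@@H](O[Si](C)(C)C(C)(C)C)[C@H]2C(=O)OC(C)(C)C | intermediate
12 | dimethyl (1-diazo-2-oxopropyl)phosphonate | COP(=O)(OC)C(=[N+]=[N-])C(C)=O | starting material
13 | (4-methoxyphenyl)methanol | COc1ccc(CO)cc1 | starting material
14 | dimethyl {1-[(4-methoxyphenyl)methoxy]-2-oxopropyl}phosphonate (racemic) | COP(=O)(OC)C(OCc1ccc(OC)cc1)C(C)=O | intermediate
15 | tert-butyl (1S,2R,3S)-3-[(tert-butyldimethylsilyl)oxy]-2-[2-(4-ethyl-2-{(1Z)-2-[(4-methoxyphenyl)methoxy]-3-oxobut-1-en-1-yl}phenyl)propan-2-yl]-2-methylcyclopropane-1-carboxylate | CCc1ccc(c(c1)/C=C(\OCc3ccc(OC)cc3)C(C)=O)C(C)(C)[C@]2(C)[C@@H](O[Si](C)(C)C(C)(C)C)[C@H]2C(=O)OC(C)(C)C | intermediate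
16 | caesium tert-butyl ester enolate of the ring-opened γ-oxo ester (formyl and CH=C(O−)Ot-Bu on C-q, R; not isolated) | CCc1ccc(c(c1)/C=C(\OCc3ccc(OC)cc3)C(C)=O)C(C)(C)[C@](C)(C=O)C=C([O-])OC(C)(C)C.[Cs+] | intermediate
17 | caesium ketone enolate of the Michael adduct (ring B closed; C-b S, C-e R, C-q R; formyl on C-q cis to the side chain on C-b; not isolated) | CCc1ccc2c(c1)[C@@H](C(OCc3ccc(OC)cc3)=C(C)[O-])[C@@H](C(=O)OC(C)(C)C)[C@@](C)(C=O)C2(C)C.[Cs+] | intermediate
18 | caesium aldolate (rings B and D closed, alkoxide on C-β, carbinol configuration undefined; not isolated) | CCc1ccc2c(c1)[C@@H]([C@@H]3OCc4ccc(OC)cc4)[C@@H](C(=O)OC(C)(C)C)[C@@](C)(C([O-])CC3=O)C2(C)C.[Cs+] | intermediate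
19 | tricyclic enone tert-butyl ester (benzo-fused bicyclo[4.3.1]decadienone; tert-butyl ester on C-e, PMB ether on C-o; C-b S, C-e R, C-q R, C-o S) | CCc1ccc2c(c1)[C@@H]([C@@H]3OCc4ccc(OC)cc4)[C@@H](C(=O)OC(C)(C)C)[C@@](C)(C=CC3=O)C2(C)C | intermediate
20 | hydroxy acid (OH on C-o, CO2H on C-e, same face; not isolated) | CCc1ccc2c(c1)[C@@H]([C@@H]3O)[C@@H](C(=O)O)[C@@](C)(C=CC3=O)C2(C)C | intermediate
21 | didebromo-salimabromide (tetracyclic lactone; C-b S, C-o S, C-e R, C-q R) | CCc1ccc2c(c1)[C@H]1[C@@H]3OC(=O)[C@H]1[C@@](C)(C=CC3=O)C2(C)C | intermediate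
22 | monobromide (Br ortho to ethyl and para to the C-b-bearing carbon; not isolated) | CCc1c(Br)cc2c(c1)[C@H]1[C@@H]3OC(=O)[C@H]1[C@@](C)(C=CC3=O)C2(C)C | intermediate
23 | salimabromide | CCc1c(Br)cc2c(c1Br)[C@H]1[C@@H]3OC(=O)[C@H]1[C@@](C)(C=CC3=O)C2(C)C | target

**Step count and risks**
Total steps: 13. Longest linear sequence: 12 (steps 1–8 and 10–13; step 9 is a one-step side branch).

Three steps most likely to fail:

1. Step 11 (proposed new method). The ester enolate may be protonated before it adds, the Michael addition may place the enone arm trans to the formyl group, or the sequence may stall before dehydration in the one-pot. The fallback separates the two bond-forming events and uses known chemistry. It sets out from 15: fluoride-triggered ring opening with intramolecular Michael trapping at low temperature (Bu4NF, THF, −40 → 0 °C, AcOH quench) should give the Michael adduct keto aldehyde F1, which is isolated and whose cis isomer is purified. Ring D is then closed in a separate enamine-mediated intramolecular aldol condensation (pyrrolidine, AcOH, toluene, 60 °C), in which the less substituted enamine of the methyl ketone attacks the aldehyde. This comes back to the route at 19.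

2. Step 7. Carbene transfer to the hindered trisubstituted enol ether may show poor facial selectivity, so the quaternary carbon would be formed in low enantiomeric purity. The fallback changes from catalyst control alone to auxiliary-based double stereodifferentiation with separation of diastereomers. It sets out from 8: cyclopropanation with (1R,2S,5R)-menthyl diazoacetate under the same copper catalyst should give the menthyl cyclopropane ester F2, purified to a single diastereomer by chromatography or crystallisation. The sequence of steps 8, 10 and 11 is then repeated on the menthyl series, giving the formyl menthyl ester F3, the α-alkoxy enone menthyl ester F4 and the tricyclic enone menthyl ester F5. Acidolysis of the PMB ether (TFA, anisole) and acid-catalysed lactonisation with loss of menthol (TsOH, toluene, 80 °C) come back to the route at 21.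

3. Step 8. The aryllithium may be consumed by attack on the ester or by proton abstraction before formylation. The fallback replaces halogen–metal exchange by cross-coupling and oxidative cleavage. It sets out from 9: Suzuki–Miyaura vinylation (K[CH2=CHBF3], Pd(OAc)2, SPhos, Cs2CO3, THF/H2O, 80 °C) should give the styrene F6, and Lemieux–Johnson cleavage (K2OsO4·2H2O cat., NaIO4, 2,6-lutidine, dioxane/H2O) comes back to the route at 11.

**Further compounds**
F1 | step 11 | tert-butyl (1S,2R,3R)-7-ethyl-3-formyl-1-{1-[(4-methoxyphenyl)methoxy]-2-oxopropyl}-3,4,4-trimethyl-1,2,3,4-tetrahydronaphthalene-2-carboxylate (side-chain centre as epimer mixture) | CCc1ccc2c(c1)[C@@H](C(OCc3ccc(OC)cc3)C(C)=O)[C@@H](C(=O)OC(C)(C)C)[C@@](C)(C=O)C2(C)C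
F2 | step 7 | (1R,2S,5R)-menthyl (1S,2R,3S)-2-[2-(2-bromo-4-ethylphenyl)propan-2-yl]-3-[(tert-butyldimethylsilyl)oxy]-2-methylcyclopropane-1-carboxylate | CCc1ccc(c(Br)c1)C(C)(C)[C@]2(C)[C@@H](O[Si](C)(C)C(C)(C)C)[C@H]2C(=O)O[C@@H]1C[C@H](C)CC[C@H]1C(C)C
F3 | step 7 | (1R,2S,5R)-menthyl (1S,2R,3S)-3-[(tert-butyldimethylsilyl)oxy]-2-[2-(4-ethyl-2-formylphenyl)propan-2-yl]-2-methylcyclopropane-1-carboxylate | CCc1ccc(c(C=O)c1)C(C)(C)[C@]2(C)[C@@H](O[Si](C)(C)C(C)(C)C)[C@H]2C(=O)O[C@@H]1C[C@H](C)CC[C@H]1C(C)C
F4 | step 7 | (1R,2S,5R)-menthyl ester analogue of 15 ((Z)-α-(PMB-oxy) enone on the arene, siloxycyclopropane 1S,2R,3S) | CCc1ccc(c(c1)/C=C(\OCc3ccc(OC)cc3)C(C)=O)C(C)(C)[C@]2(C)[C@@H](O[Si](C)(C)C(C)(C)C)[C@H]2C(=O)O[C@@H]1C[C@H](C)CC[C@H]1C(C)C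
F5 | step 7 | (1R,2S,5R)-menthyl ester analogue of 19 (C-b S, C-e R, C-q R, C-o S) | CCc1ccc2c(c1)[C@@H]([C@@H]3OCc4ccc(OC)cc4)[C@@H](C(=O)O[C@@H]1C[C@H](C)CC[C@H]1C(C)C)[C@@](C)(C=CC3=O)C2(C)C
F6 | step 8 | tert-butyl (1S,2R,3S)-3-[(tert-butyldimethylsilyl)oxy]-2-[2-(2-ethenyl-4-ethylphenyl)propan-2-yl]-2-methylcyclopropane-1-carboxylate | CCc1ccc(c(C=C)c1)C(C)(C)[C@]2(C)[C@@H](O[Si](C)(C)C(C)(C)C)[C@H]2C(=O)OC(C)(C)C
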